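**Retrosynthetic overview**
1. Target ⇐ removal of three aryl acetates and a bridging B–Ph from a cyclic phenylboronate. The C8–C(carbinol) bond is made last, by a chiral-phosphoric-acid-catalysed, boronic-acid-templated ortho-hydroxyalkylation of a 7-hydroxyflavanone with a nonenal (new step).
2. Nonenal ⇐ iminium-catalysed conjugate alkenylation of 4-acetoxycinnamaldehyde with an (E)-alkenyltrifluoroborate (sets the C–aryl stereocentre).
3. Alkenyltrifluoroborate ⇐ hydroboration of a homopropargylic alcohol ⇐ chiral-phosphoric-acid-catalysed propargylboration of 3-(4-acetoxyphenyl)propanal, itself made from the same enal.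
4. Flavanone ⇐ organocatalytic oxa-Michael cyclisation of a 2'-hydroxychalcone ⇐ Claisen–Schmidt condensation of the acetophenone with 4-acetoxybenzaldehyde.
5. Ring order: rings A and B are bought; pyranone ring C closes in step 2; the dioxaborin ring formed in step 8 is temporary and is opened in step 9.

Assumption: the facial sense of each chiral catalyst is taken from its closest published model; if a first run shows the opposite sense, the mirror-image (or pseudo-enantiomeric) catalyst is used.

**Step 1**
Reactants: 1 1-(2,4-dihydroxy-6-methoxyphenyl)ethan-1-one; 2 4-formylphenyl acetate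
Product: 3 4-[(1E)-3-(2,4-dihydroxy-6-methoxyphenyl)-3-oxoprop-1-en-1-yl]phenyl acetate
Conditions: BF3·OEt2 (2.5 equiv), 1,4-dioxane, rt; aq. NaHCO3 work-up
Reagents that add atoms: none
Why: Acid-mediated Claisen–Schmidt condensation through the boron-chelated enol gives the E-enone, and the aryl acetate, which hydroxide would cleave, survives.

**Step 2**
Reactants: 3 4-[(1E)-3-(2,4-dihydroxy-6-methoxyphenyl)-3-oxoprop-1-en-1-yl]phenyl acetate
Product: 4 4-[(2S)-7-hydroxy-5-methoxy-4-oxo-3,4-dihydro-2H-chromen-2-yl]phenyl acetate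
Conditions: N-[3,5-bis(trifluoromethyl)phenyl]-N'-(9-deoxy-epi-quinidin-9-yl)squaramide (10 mol%), toluene/THF 4:1, 0 °C
Reagents that add atoms: none
Why: Bifunctional base/hydrogen-bond catalysed intramolecular oxa-Michael addition (6-endo-trig), in which the quinuclidine activates the 2'-OH and the squaramide binds the enone carbonyl, so one enone face is attacked and C2 is set as S; the 6'-OMe group twists the chalcone and drives ring closure.

**Step 3**
Reactants: 2 4-formylphenyl acetate; 5 (triphenylphosphoranylidene)acetaldehyde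
Product: 6 4-[(1E)-3-oxoprop-1-en-1-yl]phenyl acetate
Conditions: 5 (1.05 equiv), toluene, 80 °C
Reagents that add atoms: none
Why: Wittig olefination with a stabilised ylide gives the E-enal under neutral conditions that leave the acetate intact.

**Step 4**
Reactants: 6 4-[(1E)-3-oxoprop-1-en-1-yl]phenyl acetate
Product: 7 4-(3-oxopropyl)phenyl acetate
Conditions: Hantzsch ester (1.1 equiv), dibenzylammonium trifluoroacetate (5 mol%), THF, rt
Reagents that add atoms: none
Why: Iminium-catalysed organocatalytic transfer hydrogenation reduces only the conjugated C=C bond and leaves the aldehyde and the ester untouched.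

**Step 5**
Reactants: 7 4-(3-oxopropyl)phenyl acetate; 8 allenylboronic acid pinacol ester
Product: 9 4-[(3S)-3-hydroxyhex-5-yn-1-yl]phenyl acetate
Conditions: (R)-TRIP [(R)-3,3'-bis(2,4,6-triisopropylphenyl)-1,1'-binaphthyl-2,2'-diyl hydrogen phosphate] (10 mol%), 4 Å MS, toluene, −20 °C; aq. work-up
Reagents that add atoms: none
Why: Chiral-phosphoric-acid-catalysed propargylboration through a closed six-membered SE2′ transition state, in which the acid hydrogen-bonds a boronate oxygen and the formyl C–H, delivers the propargyl group to the Re face and sets the carbinol as S.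

**Step 6**
Reactants: 9 4-[(3S)-3-hydroxyhex-5-yn-1-yl]phenyl acetate
Product: 11 potassium trifluoro[(1E,4S)-6-(4-acetoxyphenyl)-4-hydroxyhex-1-en-1-yl]borate, via O-boryl alkenylboronate 10 (not isolated)
Conditions: catecholborane (2.5 equiv), THF, 65 °C; then KHF2 (4.5 M aq.), MeOH, rt
Reagents that add atoms: catecholborane B1Oc2ccccc2O1; potassium hydrogen difluoride [K+].F[H-]F
Why: Syn, anti-Markovnikov hydroboration of the terminal alkyne gives the E-alkenylboronate (the alcohol is carried as its borate), and KHF2 converts it into the crystalline trifluoroborate while freeing the alcohol; the stereocentre is untouched.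

**Step 7**
Reactants: 6 4-[(1E)-3-oxoprop-1-en-1-yl]phenyl acetate; 11 potassium trifluoro[(1E,4S)-6-(4-acetoxyphenyl)-4-hydroxyhex-1-en-1-yl]borate
Product: 12 (3R,4E,7S)-3,9-bis(4-acetoxyphenyl)-7-hydroxynon-4-enal
Conditions: (2S,5S)-5-benzyl-2-tert-butyl-3-methylimidazolidin-4-one·HCl (20 mol%), aq. HF (1.0 equiv), DME, −20 °C
Reagents that add atoms: none
Why: Iminium-catalysed conjugate alkenylation with an alkenyltrifluoroborate (MacMillan-type Friedel–Crafts alkylation), in which the borate-activated alkene attacks the β-carbon on the face not shielded by the catalyst benzyl group, the β-borato cation collapses with retention of E geometry and HF traps BF3; this sets C3 as R.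

**Step 8**
Reactants: 4 4-[(2S)-7-hydroxy-5-methoxy-4-oxo-3,4-dihydro-2H-chromen-2-yl]phenyl acetate; 12 (3R,4E,7S)-3,9-bis(4-acetoxyphenyl)-7-hydroxynon-4-enal
Product: 13 cyclic phenylboronate of the target triacetate (2-phenyl-4H-1,3,2-benzodioxaborin ring spanning O7 and the new (1S) benzylic oxygen on C8 of flavanone 4)
Conditions: PhB(OH)2 (2.0 equiv), (R)-TRIP (10 mol%), 4 Å MS, toluene, 40 °C
Reagents that add atoms: phenylboronic acid OB(O)c1ccccc1
Why: Proposed new method: the 7-OH condenses with PhB(OH)2 to an aryloxy(phenyl)boron ester, a boron phenolate that is the aromatic counterpart of an allylboronate; (R)-TRIP hydrogen-bonds the boron-bound oxygen and the formyl C–H as in phosphoric-acid-catalysed allyl- and propargylboration, so the ortho carbon attacks the aldehyde Re face through a closed six-membered chair and sets the carbinol as S. C8 should react in preference to C6, which is shielded by the in-plane methyl of the 5-OMe group; C8 is also the usual site of electrophilic attack in 5-alkoxy-7-oxygenated flavonoids. Rearomatisation closes the dioxaborin, which locks the o-hydroxybenzyl alcohol against o-quinone methide formation and can be chromatographed. Closest known reactions: the racemic Nagata ortho-hydroxyalkylation of phenols with PhB(OH)2, and chiral-phosphoric-acid-catalysed allylboration of aldehydes.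

**Step 9**
Reactants: 13 cyclic phenylboronate of the target triacetate
Product: 14 (2S)-7-hydroxy-8-[(1S,3R,4E,7S)-1,7-dihydroxy-3,9-bis(4-hydroxyphenyl)non-4-en-1-yl]-2-(4-hydroxyphenyl)-5-methoxy-2,3-dihydro-4H-chromen-4-one (CNP0415883.1)
Conditions: NH4OAc (10 equiv), pinacol (3 equiv), MeOH/H2O 9:1, rt
Reagents that add atoms: none
Why: Near-neutral ammonium-acetate-mediated methanolysis removes only the phenolic acetates, and transesterification with pinacol takes off the boron; no acid or strong base is present, so the flavanone C2 and the electron-rich benzylic carbinol are not epimerised.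

**Compound list**
1 | 1-(2,4-dihydroxy-6-methoxyphenyl)ethan-1-one | COc1cc(O)cc(O)c1C(C)=O | starting material
2 | 4-formylphenyl acetate | CC(=O)Oc1ccc(C=O)cc1 | starting material
3 | 4-[(1E)-3-(2,4-dihydroxy-6-methoxyphenyl)-3-oxoprop-1-en-1-yl]phenyl acetate | CC(=O)Oc1ccc(/C=C/C(=O)c2c(O)cc(O)cc2OC)cc1 | intermediate
4 | 4-[(2S)-7-hydroxy-5-methoxy-4-oxo-3,4-dihydro-2H-chromen-2-yl]phenyl acetate | COc1cc(O)cc2c1C(=O)C[C@@H](c1ccc(OC(C)=O)cc1)O2 | intermediate
5 | (triphenylphosphoranylidene)acetaldehyde | O=CC=P(c1ccccc1)(c1ccccc1)c1ccccc1 | starting material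
6 | 4-[(1E)-3-oxoprop-1-en-1-yl]phenyl acetate | CC(=O)Oc1ccc(/C=C/C=O)cc1 | intermediate
7 | 4-(3-oxopropyl)phenyl acetate | CC(=O)Oc1ccc(CCC=O)cc1 | intermediate
8 | allenylboronic acid pinacol ester | C=C=CB1OC(C)(C)C(C)(C)O1 | starting material
9 | 4-[(3S)-3-hydroxyhex-5-yn-1-yl]phenyl acetate | C#CC[C@@H](O)CCc1ccc(OC(C)=O)cc1 | intermediate
10 | O-boryl alkenylboronate: 4-[(3S,5E)-3-(1,3,2-benzodioxaborol-2-yloxy)-6-(1,3,2-benzodioxaborol-2-yl)hex-5-en-1-yl]phenyl acetate (not isolated) | c1ccc2OB(/C=C/C[C@@H](OB3Oc4ccccc4O3)CCc3ccc(OC(C)=O)cc3)Oc2c1 | intermediate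
11 | potassium trifluoro[(1E,4S)-6-(4-acetoxyphenyl)-4-hydroxyhex-1-en-1-yl]borate | F[B-](F)(F)/C=C/C[C@@H](O)CCc1ccc(OC(C)=O)cc1.[K+] | intermediate
12 | (3R,4E,7S)-3,9-bis(4-acetoxyphenyl)-7-hydroxynon-4-enal | O=CC[C@H](/C=C/C[C@@H](O)CCc1ccc(OC(C)=O)cc1)c1ccc(OC(C)=O)cc1 | intermediate
13 | cyclic phenylboronate of the target triacetate: flavanone 4 carrying at C8 the (1S,3R,4E,7S)-3,9-bis(4-acetoxyphenyl)-7-hydroxynon-4-en-1-yl chain, with O7 and the C1 oxygen of the chain bridged by B–Ph | COc1cc2OB(c3ccccc3)O[C@@H](C[C@H](/C=C/C[C@@H](O)CCc3ccc(OC(C)=O)cc3)c3ccc(OC(C)=O)cc3)c2c2c1C(=O)C[C@@H](c1ccc(OC(C)=O)cc1)O2 | intermediate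
14 | (2S)-7-hydroxy-8-[(1S,3R,4E,7S)-1,7-dihydroxy-3,9-bis(4-hydroxyphenyl)non-4-en-1-yl]-2-(4-hydroxyphenyl)-5-methoxy-2,3-dihydro-4H-chromen-4-one | COc1cc(O)c([C@@H](O)C[C@H](/C=C/C[C@@H](O)CCc2ccc(O)cc2)c2ccc(O)cc2)c2c1C(=O)C[C@@H](c1ccc(O)cc1)O2 | target

**Step count and risks**
Total steps: 9. Longest linear sequence: 7 (steps 3, 4, 5, 6, 7, 8, 9, from 2).

The three steps most likely to fail:

Step 8 (the proposed new step). It may give the C6 regioisomer, poor facial control, or no reaction at 40 °C. Any C6 isomer is removed at the stage of the boronate. The fallback sets out from 4 and 12 and uses only known chemistry. The thermal Nagata protocol (PhB(OH)2, cat. EtCO2H, toluene, 80 °C, water removal) forms the same C8–C bond without facial control and gives the benzodioxaborin as a mixture of carbinol epimers F1. Exchange with pinacol frees the epimeric o-hydroxybenzyl alcohol triacetates F2. MnO2 in CH2Cl2 oxidises only the benzylic alcohol and gives the o-hydroxyaryl ketone F3. Reduction with B-chlorodiisopinocampheylborane (THF, −25 °C) is directed by the 7-OH: hydride is delivered intramolecularly from the aryloxyboron species, so the C4 ketone is spared, and the product is the (1S)-carbinol triacetate F4. F4 is deacetylated under the conditions of step 9, so the fallback comes back at 14.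

Step 2. Unactivated 2'-hydroxychalcones often cyclise with only moderate enantioselectivity, and the free 4'-OH may ion-pair with the catalyst. The fallback sets out from 1. Formylation and cyclisation (HCO2Et, NaH, THF; then HCl, AcOH) give 7-hydroxy-5-methoxychromone F5. Enantioselective conjugate addition of (4-acetoxyphenyl)boronic acid with Pd(OCOCF3)2 and a t-BuPyOx ligand (NH4PF6, H2O, ClCH2CH2Cl, 60 °C) then gives the flavanone directly, so the fallback comes back at 4.

Step 7. An alkyl-substituted alkenyltrifluoroborate is a weaker π-nucleophile than the styryl and heteroaryl borates for which this iminium reaction is established. The fallback sets out from 11 and 6. Hydrolysis of 11 (SiO2, H2O, EtOAc) gives [(1E,4S)-6-(4-acetoxyphenyl)-4-hydroxyhex-1-en-1-yl]boronic acid F6. F6 is added to 6 by a Hayashi–Miyaura 1,4-addition with [RhCl(C2H4)2]2 and a chiral bicyclo[2.2.2]octadiene ligand (Et3N, dioxane/H2O, 40 °C), so the fallback comes back at 12.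

**Further compounds**
F1 | step 8 | benzodioxaborin 13 as a mixture of epimers at the boron-bound benzylic carbon | COc1cc2OB(c3ccccc3)OC(C[C@H](/C=C/C[C@@H](O)CCc3ccc(OC(C)=O)cc3)c3ccc(OC(C)=O)cc3)c2c2c1C(=O)C[C@@H](c1ccc(OC(C)=O)cc1)O2
F2 | step 8 | o-hydroxybenzyl alcohol triacetates, mixture of epimers at the benzylic carbinol | COc1cc(O)c(C(O)C[C@H](/C=C/C[C@@H](O)CCc2ccc(OC(C)=O)cc2)c2ccc(OC(C)=O)cc2)c2c1C(=O)C[C@@H](c1ccc(OC(C)=O)cc1)O2
F3 | step 8 | o-hydroxyaryl ketone triacetate (C8 acyl flavanone) | COc1cc(O)c(C(=O)C[C@H](/C=C/C[C@@H](O)CCc2ccc(OC(C)=O)cc2)c2ccc(OC(C)=O)cc2)c2c1C(=O)C[C@@H](c1ccc(OC(C)=O)cc1)O2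
F4 | step 8 | (1S)-carbinol triacetate of the target | COc1cc(O)c([C@@H](O)C[C@H](/C=C/C[C@@H](O)CCc2ccc(OC(C)=O)cc2)c2ccc(OC(C)=O)cc2)c2c1C(=O)C[C@@H](c1ccc(OC(C)=O)cc1)O2
F5 | step 2 | 7-hydroxy-5-methoxy-4H-chromen-4-one | COc1cc(O)cc2occc(=O)c12
F6 | step 7 | [(1E,4S)-6-(4-acetoxyphenyl)-4-hydroxyhex-1-en-1-yl]boronic acid | OB(O)/C=C/C[C@@H](O)CCc1ccc(OC(C)=O)cc1
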